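Slowness is what I want to measure in this flask: how long does one molecule of free starting material wait before a chain takes it?

starting material 0.30 M; gas 36 mM (held); scavenger 0.450 M; initiator 7.5 mM; time 12 h

    initiator → 2 initiating radical (k1 = 6.35 × 10⁻⁴ h⁻¹)
    starting material + initiating radical → capped initiator + first chain carrier (k2 = 4.06 × 10⁵ M⁻¹ s⁻¹)
    reagent + first chain carrier → target + second chain carrier (k3 = 85000 M⁻¹ s⁻¹)
    starting material + second chain carrier → released group + first chain carrier (k4 = 42400 M⁻¹ s⁻¹)
    2 first chain carrier → ended chains A (k5 = 9.7 × 10⁶ M⁻¹ s⁻¹)
    2 second chain carrier → ended chains B (k6 = 1.3 × 10⁹ M⁻¹ s⁻¹)
    gas ⇌ reagent, rate k7*(csat - [reagent]) (k7 = 44.7 h⁻¹, csat = 36 mM)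
    starting material + released group ⇌ idle adduct, settled at all times (K8 = 15.4 M⁻¹)
    scavenger + released group → scavenged by-product (k9 = 0.977 M⁻¹ h⁻¹)

- a species is counted by the starting material in it: one ended chains A counts as two
- amounts and yields of released group count idle adduct too
- for a step with 2 of a species take k times the square, and two of it per event
- at the start none of reagent is dissolved
- run time (flask): 12 h

* the target standing at 12 h, as a percentage of the starting material charged
* concentration of reagent in solution at 12 h, in percent of saturation

In 12 h hardly any of the initiator breaks, so the flask receives radicals at a steady 0.00953 mM h⁻¹. They end in pairs, and at the start the ending of first chain carriers runs at 0.129 of the ending of second chain carriers, so I let the second carriers do the ending. Supply equal to ending then puts [second chain carrier] at 1.01 × 10⁻⁹ M, the root of the breaking constant times [initiator] over the ending constant.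

Free starting material therefore falls in a pseudo-first-order way, at 42400 M⁻¹ s⁻¹ times that concentration. This gives 4.50 h as the time in which a free molecule has an even chance of being taken, my chain half-life. The run holds 2.67 of these, so on this clock 84.2% of the charge reaches target. But released group holds starting material as idle adduct, and a held molecule waits, so I commit to less than that, without a figure. Gas can deliver 1.61 M h⁻¹ against a draw of 0.0462 M h⁻¹ at the start, so I expect [reagent] within 2.87% of saturation.

The forecast gives 71% and 99.5%, with starting material “being tied up as idle adduct until the slow scavenger clears the released group”.

The flask gives 71.3% and 99.5%. Its half-life of starting material by the chain step at 12.0 h reads 4.5 h, matching my 4.50 h. Target stands 13 percentage points below my clock's figure, with 11.1% in idle adduct.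

The neighbour charged with 0.75 M keeps the same initiator, so I try the same clock there, which gives 84.2%. But with its full charge free and [reagent] at saturation, the ending of first chain carriers in that neighbour reckons to 0.806 of the ending of second chain carriers, more than the 0.129 of the first flask, so my neglect of it does not carry over and the figure is a rough one. That neighbour computes to 62.7%, with 22.0% in idle adduct.

All constants are assumed; the flask was simulated.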